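**Remarks on the chemistry**

- Structure check: the CIP descriptors derived from the SMILES strings of the target, 10, 12, 14 and the key-step products of the three alternatives are mutually consistent, so no structure needed correcting. The target is 3R,4R in both lactones (hydroxyl cis, ring A benzyl trans to the C4 arm). The spatial arrangement at C4 is the same from 6 to 15, but its descriptor is S in 6–9 and R from 10 on, because the C3 oxygen changes the CIP ranking.
- Stoichiometry: the route is two-directional. Step 1 joins two molecules of 1 into one molecule of 2. Steps 2, 3, 6 and 8 each attach two molecules of the monofunctional partner to the biaryl.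
- Precursor design: the free-hydroxyl bis(lactone) on the O-benzylated biaryl is kept. Two refinements are made: 10 is used as whatever C3 epimer mixture step 6 delivers, and the bromide 12 is made fresh in one step.
- Assumption: the (R,R) enantiomer of Et-DuPhos on rhodium is taken to deliver the (S)-configured 2-(arylmethyl)succinate half-ester (by analogy with the enamide sense of this ligand class). If the sense were reversed, the other ligand enantiomer would be used with no other change.
- Assumption: 4-(benzyloxy)-3-methoxybenzyl alcohol is taken as a catalogue compound, which saves one step compared with starting from the aldehyde.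

## Structural features

The target is a C2-symmetric dimer of two α-hydroxy-α,β-dibenzyl-γ-butyrolactones (O1, C2 carbonyl, C3, C4, C5), joined by a single aryl–aryl bond between C5 and C5' of the guaiacyl rings (rings B and B') that hang on the C4 methylene arms. Each lactone has two adjacent stereocentres: the fully substituted carbinol C3 (R), which carries OH, the lactone carbonyl and the 4-hydroxy-3-methoxybenzyl group of ring A, and the tertiary C4 (R), which carries the CH2 arm to ring B; the two benzyl-type groups are trans and the hydroxyl is cis to the C4 arm. The two stereo-pairs are separated by the whole biaryl, so neither lactone can control the other, and an error in one arm gives a diastereomer that differs only at a remote site. The biaryl axis has only two ortho substituents (the oxygens at C4 and C4' of rings B and B') and is therefore not a stable stereo-element. The fragile groups are the four free phenols (two of them forming an oxidation-prone 2,2'-biphenol), the two lactones (hydroxide, hydride) and the tertiary α-hydroxy lactone units. The real difficulty is to build the quaternary C3 carbinol twice, in the correct relation to C4 and in one absolute sense. The key step uses the fact that C3 sits between the C2 carbonyl and the stereogenic C4 inside a five-membered ring: as a planar alkoxide–enolate, C3 has one face screened by the C4 arm, so the ring A benzyl group can be brought in last and trans to that arm.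

## Logic of the disconnections

15 ⇒ 14. The four phenolic O–H bonds are traced back to four aryl O–CH2Ph bonds. The phenols would not survive strong base or oxidants, and one protecting group of a single kind allows a single final operation. The forward step must cleave only aryl benzyl ethers; C3–OH is tertiary and not benzylic, and C5–O1 is not benzylic, so hydrogenolysis is selective.

14 ⇒ 10 + 12. The two C3–CH2(ring A) bonds are cut. This removes both quaternary centres and both outer rings at once and leaves 10, whose only stereocentres that matter are the two C4 atoms. The forward step must alkylate two enolised C3 atoms on the face opposite the C4 arm, at carbon and not at oxygen, through the tetra-anion 13; it must do so twice on one molecule.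

12 ⇒ 11. The C–Br bond is cut back to C–OH. Being an electron-rich benzylic halide, 12 does not keep well and should be made from 11 immediately before use.

10 ⇒ 8. The two C3–O bonds are cut. This leaves 8 with one stereocentre per ring and no oxygen at C3. The forward step is an enolate oxidation through 9; its facial selectivity is not critical, because C3 is flattened again in the key step.

8 ⇒ 6. The two lactone C2–O1 bonds are opened and C5 is raised to the ester oxidation level, by way of 7. This converts each ring into an acyclic succinate half-ester arm of 6, whose two carboxyl termini are already differentiated. The forward step must reduce the ester and leave the carboxylate untouched.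

6 ⇒ 5. The C4–H bond and the neighbouring benzylic C–H bond of each arm are removed to give the two trisubstituted alkenes of 5. All stereochemistry is thereby erased; the forward step is a two-fold catalytic asymmetric hydrogenation, which must set both remote centres in the same absolute sense and spare the benzyl ethers.

5 ⇒ 3 + 4. The two C=C bonds between the benzylic carbons and the succinate α-carbons are cut. The entire four-carbon lactone precursor of each arm comes from 4 in one condensation (two molecules of 4 per molecule of 3), which by its mechanism delivers the half-ester with the ester on the alkene-bearing carbon.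

3 ⇒ 2 ⇒ 1. The two O–benzyl bonds are removed, and then the C5–C5' biaryl bond is cut, which halves the molecule into two molecules of 1. The biaryl core is thus made first, by oxidative coupling of 1, whose para position and one ortho position are blocked, so that no cross-coupling or regiochemical problem arises later.

## Other disconnections considered

Alternative 1: The cut is the C3–C4 bond of each lactone. The forward key step would be a two-fold Ireland–Claisen rearrangement of the bis-ester A2, in which each arm of the biaryl ends in a CH2–CH=CH–CH(CH3)–O allylic ester of a 2-benzyloxy-3-arylpropanoyl unit carrying ring A. Enolisation with LiN(iPr)2 and silylation with Me3SiCl, with the benzyloxy group held cis to the silyloxy group by lithium chelation, would be followed by two chair rearrangements that give the bis-acid A1 with two (E)-propenyl groups. In its favour: both stereocentres of a lactone arise in one concerted event, and the crowded quaternary C3 is formed intramolecularly, not by an intermolecular attack on a fully substituted carbon; on this point it is the better of the two plans. A chair analysis shows what it demands: with the chelated enolate, the arm alkene must be (Z) and the carbinol carbon (R) for the hydroxyl to end up cis to the C4 arm; an (E)-alkene would lead to the C4 epimer. Against it here: two geometrically pure (Z)-alkenes and two enantiopure carbinols must be built on the biaryl, the geometry of a tetrasubstituted enolate must be held by chelation twice, and A1 still lacks both lactone rings. The propenyl groups would have to be cleaved oxidatively in the presence of four electron-rich arenes, then reduced and lactonised, discarding two carbons per arm, and six benzyl ethers (two of them tertiary) would have to be removed. In structural terms it builds the ring bond and not the exocyclic one; in mechanistic terms it replaces a facial bias by a pericyclic transfer of chirality, which is equally defensible; in step economy it is clearly the longer plan, at roughly a dozen operations or more against nine.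

Alternative 2: The cut is the C3–O bond. The forward key step would be a double Baeyer–Villiger oxidation of the bis(3-acetyl lactone) A4 with buffered CF3CO3H, the quaternary C3 migrating with retention to give the di-O-acetate A3. A4 would come from 8 by C-acetylation and then alkylation with 12, the benzyl group again entering anti to the C4 arm. In its favour: the C–C bond at C3 is made from a stabilised β-keto lactone enolate under mild base, so no tetra-anion is needed, which is an operational advantage over the chosen plan; the stereocontrol logic of the alkylation is the same as in the chosen plan (equal on that point), and retention in the 1,2-shift is secured by mechanism. Against it here: the migrating carbon bears the electron-withdrawing lactone carbonyl, which lowers its migratory aptitude relative to an ordinary tertiary carbon and forces the use of a strong peracid; that peracid is a real threat to four alkoxy-substituted arenes. The non-enolisable β-keto lactone is also open to retro-Claisen loss of the acetyl group, and the acetates must later be removed without opening the lactones. It needs two operations more than the chosen plan (acetylation and acetate cleavage), about eleven steps against nine.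

Alternative 3: The cut is the C4–CH2(ring B) bond. The forward key step would be a two-fold Fráter–Seebach alkylation: two alkoxide–enolates of dimethyl (R)-malate A6 would displace both bromides of the biaryl bis(benzyl bromide) A7 (two steps from 3), anti to the hydroxyl, to give the (2R,3S)-configured tetraester A5. In its favour: C4 is set from the chiral pool by a well-understood substrate-controlled reaction, with no chiral precious-metal catalyst; on the source of absolute configuration it is the equal of the chosen plan and arguably the more robust. Against it here: the skeleton is not complete after this step, since ring A must still be attached at the carbinol carbon. Four further operations (ester hydrolysis, temporary tying-up of the hydroxy-acid end, reduction of the other carboxyl group, lactonisation) would lead to the cis bis(hydroxy lactone) A8, whose tetra-anion is again 13. The alternative therefore replaces steps 3–6 and not the key step. The ester that must be reduced is the one remote from the hydroxyl, the opposite of the usual preference in malate reductions; the (R)-malate is the less available enantiomer; and any imperfect selectivity at either of the two remote sites adds diastereomers statistically. In step economy it needs about seven operations from 3 to reach the stage of 10, against four in the chosen plan.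

Key step: step 8

## Route

Step 1
Reactants: 1 vanillin (two molecules, joined at C5)
Product: 2 dehydrodivanillin (6,6'-dihydroxy-5,5'-dimethoxybiphenyl-3,3'-dicarbaldehyde)
Conditions: FeSO4·7H2O (cat.), Na2S2O8 (0.55 equiv per mol of 1), H2O, 50 °C
Reagents that add atoms: vanillin (the second molecule of 1), COc1cc(C=O)ccc1O
Why: Iron-catalysed persulfate oxidative phenol coupling (dehydrodimerisation): two phenoxyl radicals of 1 combine at C5 and the bis-dienone tautomerises, so that two C8H8O3 units give one C16H14O6 with loss of two hydrogen atoms to the oxidant. The para position of 1 is blocked by the formyl group and one ortho position by OMe, so C–C coupling should occur at C5 only. The sparingly soluble dimer should precipitate, which protects it from further oxidation.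

Step 2
Reactants: 2 dehydrodivanillin
Product: 3 6,6'-bis(benzyloxy)-5,5'-dimethoxybiphenyl-3,3'-dicarbaldehyde
Conditions: BnBr (2.5 equiv), K2CO3, DMF, 60 °C
Reagents that add atoms: benzyl bromide (two molecules), BrCc1ccccc1
Why: Williamson ether synthesis on the two phenoxides; the aldehydes are inert to carbonate, and benzyl is chosen because all four phenol protecting groups of the route can then be removed together at the end.

Step 3
Reactants: 3 6,6'-bis(benzyloxy)-5,5'-dimethoxybiphenyl-3,3'-dicarbaldehyde; 4 dimethyl succinate (two molecules)
Product: 5 (3E,3'E)-4,4'-[6,6'-bis(benzyloxy)-5,5'-dimethoxybiphenyl-3,3'-diyl]bis[3-(methoxycarbonyl)but-3-enoic acid] (two-fold Stobbe half-ester)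
Conditions: 4 (4 equiv), NaOMe (5 equiv), MeOH–THF, reflux; then aq HCl
Reagents that add atoms: none
Why: Two-fold Stobbe condensation; aldol addition, lactonisation and E1cB ring opening give in each arm the carboxylate with the ester on the alkene-bearing carbon, and formation of the carboxylate stops any second condensation; the (E)-alkene (aryl trans to the ester) is the expected major isomer.

Step 4
Reactants: 5 two-fold Stobbe half-ester
Product: 6 (3S,3'S)-4,4'-[6,6'-bis(benzyloxy)-5,5'-dimethoxybiphenyl-3,3'-diyl]bis[3-(methoxycarbonyl)butanoic acid]
Conditions: H2 (5 bar), [Rh(cod)((R,R)-Et-DuPhos)]OTf (1 mol% per alkene), MeOH, 25 °C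
Reagents that add atoms: none
Why: Catalytic asymmetric hydrogenation of an itaconate-type half-ester; the alkene and the carboxyl arm chelate to cationic monovalent rhodium and the C2-symmetric bisphospholane selects the alkene face, so each arm is reduced independently and the catalyst alone sets the new stereocentre (S in both arms); this homogeneous catalyst does not cleave benzyl ethers.

Step 5
Reactants: 6 bis[(S)-succinate half-ester]
Product: 8 (4S,4'S)-4,4'-{[6,6'-bis(benzyloxy)-5,5'-dimethoxybiphenyl-3,3'-diyl]bis(methylene)}bis(dihydrofuran-2(3H)-one), via bis(hydroxy acid) 7 (not isolated)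
Conditions: KOH (2.0 equiv), EtOH, 0 °C; CaCl2, NaBH4, EtOH, −10 °C → rt; then 2 M HCl, rt
Reagents that add atoms: none
Why: Chemoselective borohydride reduction: Ca(BH4)2 made in the flask reduces the methyl esters while the potassium carboxylates are inert, and acidification lactonises the γ-hydroxy acid 7 to the five-membered lactone; the stereocentre is not touched (the low temperature limits enolisation of the ester before it is reduced).

Step 6
Reactants: 8 bis[(S)-β-(arylmethyl) lactone]
Product: 10 (3S,4R,3'S,4'R)-4,4'-{[6,6'-bis(benzyloxy)-5,5'-dimethoxybiphenyl-3,3'-diyl]bis(methylene)}bis(3-hydroxydihydrofuran-2(3H)-one) (hydroxyl trans to the C4 arm), via disodium bis(lactone enolate) 9 (not isolated)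
Conditions: NaN(SiMe3)2 (2.3 equiv), THF, −78 °C; 2-(phenylsulfonyl)-3-phenyloxaziridine (2.6 equiv), −78 °C; AcOH
Reagents that add atoms: 2-(phenylsulfonyl)-3-phenyloxaziridine (two molecules; each delivers one oxygen atom), O=S(=O)(c1ccccc1)N1OC1c1ccccc1
Why: Enolate oxidation with an N-sulfonyloxaziridine; the oxidant should approach each enolate of 9 anti to the C4 arm and give mainly the trans (3S) alcohol, but any C3 epimer is equally useful because step 8 enolises C3 again; the sodium counter-ion limits addition of the enolate to the sulfonimine by-product, and C4 is not enolisable.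

Step 7
Reactants: 11 4-(benzyloxy)-3-methoxybenzyl alcohol
Product: 12 4-(benzyloxy)-3-methoxybenzyl bromide
Conditions: PBr3 (0.4 equiv), Et2O, 0 °C; used at once
Reagents that add atoms: phosphorus tribromide, BrP(Br)Br
Why: Conversion of a benzylic alcohol into the bromide through its phosphite ester (SN2 by bromide); the aryl benzyl ether survives the short cold reaction, and immediate use avoids decomposition of the electron-rich benzylic bromide.

Step 8
Reactants: 10 bis(α-hydroxy lactone); 12 4-(benzyloxy)-3-methoxybenzyl bromide (two molecules)
Product: 14 tetra-O-benzyl bis-5,5-nortrachelogenin (3R,4R,3'R,4'R), via tetralithium bis(alkoxide–enolate) 13 (not isolated)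
Conditions: LiN(SiMe3)2 (4.4 equiv), THF, −78 → −40 °C; 12 (2.6 equiv), THF–DMPU, −78 → −20 °C; AcOH
Reagents that add atoms: none
Why: Four equivalents of LiN(SiMe3)2 remove both O–H and both C3–H protons of 10 and give in each lactone a lithium alkoxide–enolate (13) in which C3 is planar, so both C3 epimers of 10 converge on one species. Each enolate carbon then displaces bromide from one molecule of 12 in an SN2 reaction and forms the C3–CH2(ring A) bond; no ring is closed. The closest known reaction type is the anti-selective C-alkylation of dianions of α-hydroxy-β-substituted γ-butyrolactones. The two new quaternary stereocentres (C3 and C3') are controlled by the adjacent C4 stereocentre: the CH2 arm to the biaryl screens the cis face of the nearly flat five-membered enolate, so the electrophile should enter trans to it, leaving the oxygen cis to the arm, which corresponds to R at C3 in both rings. The two lactones are insulated from each other by the biaryl and should react with the same local bias, which leads to the C2-symmetric product. The step needs C- over O-alkylation; this is secured by the tightly lithium-bound alkoxide and ring oxygen on one side and by the soft, reactive benzylic bromide on the other. DMPU is added to loosen aggregates of the tetra-anion so that the second alkylation does not lag behind the first, and oxygen is excluded rigorously because the ene-diolate is easily oxidised. The benzyl and methyl aryl ethers are inert to the amide base.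

Step 9
Reactants: 14 tetra-O-benzyl bis-5,5-nortrachelogenin
Product: 15 bis-5,5-nortrachelogenin (3R,4R,3'R,4'R)
Conditions: H2 (1 atm), Pd/C (10%), EtOAc–MeOH, rt
Reagents that add atoms: none
Why: Hydrogenolysis of the four aryl benzyl ethers; the tertiary C3 alcohols and the lactone C5–O1 bonds are not benzylic and should stay intact, and no stereocentre is affected under these neutral conditions.

## Compound list

1 | vanillin | COc1cc(C=O)ccc1O | starting material
2 | dehydrodivanillin (6,6'-dihydroxy-5,5'-dimethoxybiphenyl-3,3'-dicarbaldehyde) | COc1cc(C=O)cc(c1O)-c1cc(C=O)cc(OC)c1O | intermediate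
3 | 6,6'-bis(benzyloxy)-5,5'-dimethoxybiphenyl-3,3'-dicarbaldehyde | COc1cc(C=O)cc(c1OCc1ccccc1)-c1cc(C=O)cc(OC)c1OCc1ccccc1 | intermediate
4 | dimethyl succinate | COC(=O)CCC(=O)OC | starting material
5 | (3E,3'E)-4,4'-[6,6'-bis(benzyloxy)-5,5'-dimethoxybiphenyl-3,3'-diyl]bis[3-(methoxycarbonyl)but-3-enoic acid] | COC(=O)/C(CC(=O)O)=C/c1cc(OC)c(OCc2ccccc2)c(c1)-c1cc(/C=C(\CC(=O)O)C(=O)OC)cc(OC)c1OCc1ccccc1 | intermediate
6 | (3S,3'S)-4,4'-[6,6'-bis(benzyloxy)-5,5'-dimethoxybiphenyl-3,3'-diyl]bis[3-(methoxycarbonyl)butanoic acid] | COC(=O)[C@H](CC(=O)O)Cc1cc(OC)c(OCc2ccccc2)c(c1)-c1cc(C[C@@H](CC(=O)O)C(=O)OC)cc(OC)c1OCc1ccccc1 | intermediate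
7 | (3S,3'S)-4,4'-[6,6'-bis(benzyloxy)-5,5'-dimethoxybiphenyl-3,3'-diyl]bis[3-(hydroxymethyl)butanoic acid] | OC[C@H](CC(=O)O)Cc1cc(OC)c(OCc2ccccc2)c(c1)-c1cc(C[C@@H](CC(=O)O)CO)cc(OC)c1OCc1ccccc1 | intermediate (not isolated)
8 | (4S,4'S)-4,4'-{[6,6'-bis(benzyloxy)-5,5'-dimethoxybiphenyl-3,3'-diyl]bis(methylene)}bis(dihydrofuran-2(3H)-one) | O=C1OC[C@H](C1)Cc1cc(OC)c(OCc2ccccc2)c(c1)-c1cc(C[C@@H]2COC(=O)C2)cc(OC)c1OCc1ccccc1 | intermediate
9 | disodium bis(lactone enolate) of 8 (C4 arrangement unchanged) | [Na+].[Na+].[O-]C1=C[C@@H](CO1)Cc1cc(OC)c(OCc2ccccc2)c(c1)-c1cc(C[C@@H]2COC([O-])=C2)cc(OC)c1OCc1ccccc1 | intermediate (not isolated)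
10 | (3S,4R,3'S,4'R)-4,4'-{[6,6'-bis(benzyloxy)-5,5'-dimethoxybiphenyl-3,3'-diyl]bis(methylene)}bis(3-hydroxydihydrofuran-2(3H)-one) | O[C@@H]1C(=O)OC[C@H]1Cc1cc(OC)c(OCc2ccccc2)c(c1)-c1cc(C[C@@H]2COC(=O)[C@H]2O)cc(OC)c1OCc1ccccc1 | intermediate
11 | 4-(benzyloxy)-3-methoxybenzyl alcohol | COc1cc(CO)ccc1OCc1ccccc1 | starting material
12 | 4-(benzyloxy)-3-methoxybenzyl bromide | COc1cc(CBr)ccc1OCc1ccccc1 | intermediate
13 | tetralithium bis(alkoxide–enolate) of 10 (C3 planar, C4 arrangement unchanged) | [Li+].[Li+].[Li+].[Li+].[O-]C1=C([O-])OC[C@H]1Cc1cc(OC)c(OCc2ccccc2)c(c1)-c1cc(C[C@@H]2COC([O-])=C2[O-])cc(OC)c1OCc1ccccc1 | intermediate (not isolated)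
14 | tetra-O-benzyl bis-5,5-nortrachelogenin (3R,4R,3'R,4'R) | COc1cc(C[C@]2(O)C(=O)OC[C@H]2Cc2cc(OC)c(OCc3ccccc3)c(-c3cc(C[C@@H]4COC(=O)[C@@]4(O)Cc4ccc(OCc5ccccc5)c(OC)c4)cc(OC)c3OCc3ccccc3)c2)ccc1OCc1ccccc1 | intermediate
15 | bis-5,5-nortrachelogenin (3R,4R,3'R,4'R) | COc1cc(C[C@]2(O)C(=O)OC[C@H]2Cc2cc(OC)c(O)c(-c3cc(C[C@@H]4COC(=O)[C@@]4(O)Cc4ccc(O)c(OC)c4)cc(OC)c3O)c2)ccc1O | target

## Step count and risk

Total: 9 steps. Longest linear sequence: 8 steps (1 → 2 → 3 → 5 → 6 → 8 → 10 → 14 → 15); step 7 is a one-step side branch.

Step 8 (key step). The most likely failures are incomplete two-fold alkylation and erosion of facial selectivity at one of the two sites, because the tetra-anion is highly aggregated and the second alkylation takes place on an already crowded dianion; competing oxidation of the ene-diolate by traces of oxygen is a further concern. Fallback (aldol in place of alkylation): setting out from 10, the tetra-anion 13 is generated as before and treated at −78 °C with 4-(benzyloxy)-3-methoxybenzaldehyde (COc1cc(C=O)ccc1OCc1ccccc1), a smaller and far more reactive electrophile for which O-alkylation is not an issue and which should also add anti to the C4 arm. This gives the bis-aldol adduct F1, whose benzylic carbinol configuration is irrelevant. Hydrogenation of F1 over Pd/C in AcOH should remove the four benzyl ethers and then the two benzylic hydroxyls, whose C–O bonds are activated by the para-hydroxyl groups uncovered by debenzylation; the fallback re-enters the route at 15.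

Step 4. The most likely failure is imperfect enantioface control at one of the two alkenes; this would introduce a diastereomer with one wrong arm that is hard to remove, because the two centres are remote from each other. Fallback (auxiliary control in place of catalyst control): setting out from 3, Knoevenagel–Doebner condensation with malonic acid (pyridine, piperidine) gives the bis(cinnamic acid) F2. Hydrogenation of the alkenes over RhCl(PPh3)3, which spares the benzyl ethers, gives the bis(3-arylpropanoic acid) F3. N-Acylation of (R)-4-benzyloxazolidin-2-one with F3 (t-BuCOCl, Et3N, LiCl, THF) gives the bis(imide) F4. Alkylation of its sodium enolates (NaN(SiMe3)2, tert-butyl bromoacetate), anti to the auxiliary benzyl group, gives the bis(alkylated imide) F5. Reduction with LiBH4 removes the auxiliary and gives the bis(hydroxy tert-butyl ester) F6, which lactonises with CF3CO2H and re-enters the route at 8. Diastereomers can be removed at F5, where each wrong centre is adjacent to an auxiliary.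

Step 6. The most likely failures are incomplete oxidation of the second enolate and consumption of enolate by addition to the sulfonimine by-product. Fallback (Rubottom oxidation in place of direct enolate oxidation): setting out from 8, enolisation with LiN(iPr)2 and trapping with Me3SiCl gives the bis(silyl ketene acetal) F7. Oxidation of F7 with mCPBA at low temperature, followed by acidic desilylation, should give 10 through epoxidation and silyl migration; the very reactive ketene acetals are oxidised much faster than the alkoxyarenes, and the C3 configuration again does not matter.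

## Further compounds

F1 | step 8 | bis-aldol adduct: 14 with a hydroxyl on each ring A benzylic carbon (carbinol configuration not controlled) | COc1cc(C(O)[C@]2(O)C(=O)OC[C@H]2Cc2cc(OC)c(OCc3ccccc3)c(-c3cc(C[C@@H]4COC(=O)[C@@]4(O)C(O)c4ccc(OCc5ccccc5)c(OC)c4)cc(OC)c3OCc3ccccc3)c2)ccc1OCc1ccccc1
F2 | step 4 | (2E,2'E)-3,3'-[6,6'-bis(benzyloxy)-5,5'-dimethoxybiphenyl-3,3'-diyl]bis(prop-2-enoic acid) | OC(=O)/C=C/c1cc(OC)c(OCc2ccccc2)c(c1)-c1cc(/C=C/C(=O)O)cc(OC)c1OCc1ccccc1
F3 | step 4 | 3,3'-[6,6'-bis(benzyloxy)-5,5'-dimethoxybiphenyl-3,3'-diyl]dipropanoic acid | OC(=O)CCc1cc(OC)c(OCc2ccccc2)c(c1)-c1cc(CCC(=O)O)cc(OC)c1OCc1ccccc1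
F4 | step 4 | bis[N-(3-arylpropanoyl)] imide of (R)-4-benzyloxazolidin-2-one | O=C(CCc1cc(OC)c(OCc2ccccc2)c(c1)-c1cc(CCC(=O)N2[C@H](Cc3ccccc3)COC2=O)cc(OC)c1OCc1ccccc1)N1[C@H](Cc2ccccc2)COC1=O
F5 | step 4 | bis(imide) alkylated with CH2CO2tBu at each α-carbon (S at both new centres) | CC(C)(C)OC(=O)C[C@H](Cc1cc(OC)c(OCc2ccccc2)c(c1)-c1cc(C[C@@H](CC(=O)OC(C)(C)C)C(=O)N2[C@H](Cc3ccccc3)COC2=O)cc(OC)c1OCc1ccccc1)C(=O)N1[C@H](Cc2ccccc2)COC1=O
F6 | step 4 | di-tert-butyl (3S,3'S)-4,4'-[6,6'-bis(benzyloxy)-5,5'-dimethoxybiphenyl-3,3'-diyl]bis[3-(hydroxymethyl)butanoate] | CC(C)(C)OC(=O)C[C@H](Cc1cc(OC)c(OCc2ccccc2)c(c1)-c1cc(C[C@@H](CC(=O)OC(C)(C)C)CO)cc(OC)c1OCc1ccccc1)CO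
F7 | step 6 | bis(trimethylsilyl ketene acetal) of 8 | C[Si](C)(C)OC1=C[C@@H](CO1)Cc1cc(OC)c(OCc2ccccc2)c(c1)-c1cc(C[C@@H]2COC(O[Si](C)(C)C)=C2)cc(OC)c1OCc1ccccc1
A1 | alternative 1 | two-fold 2-benzyloxy-2-(4-benzyloxy-3-methoxybenzyl)-3-(arylmethyl)hex-4-enoic acid on the O-benzylated biaryl, (E)-alkenes | COc1cc(C[C@](OCc2ccccc2)(C(=O)O)[C@@H](/C=C/C)Cc2cc(OC)c(OCc3ccccc3)c(c2)-c2cc(C[C@H](/C=C/C)[C@@](OCc3ccccc3)(C(=O)O)Cc3ccc(OCc4ccccc4)c(OC)c3)cc(OC)c2OCc2ccccc2)ccc1OCc1ccccc1
A2 | alternative 1 | bis-ester: each biaryl arm as (Z)-CH2–CH=CH–CH(CH3)–O ester, (R) at the carbinol carbon, of 2-benzyloxy-3-(4-benzyloxy-3-methoxyphenyl)propanoic acid (α-carbon of either configuration, lost on enolisation) | COc1cc(CC(OCc2ccccc2)C(=O)O[C@H](C)/C=C\Cc2cc(OC)c(OCc3ccccc3)c(c2)-c2cc(C/C=C\[C@@H](C)OC(=O)C(OCc3ccccc3)Cc3ccc(OCc4ccccc4)c(OC)c3)cc(OC)c2OCc2ccccc2)ccc1OCc1ccccc1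
A3 | alternative 2 | tetra-O-benzyl bis-5,5-nortrachelogenin di-O-acetate | COc1cc(C[C@]2(OC(C)=O)C(=O)OC[C@H]2Cc2cc(OC)c(OCc3ccccc3)c(-c3cc(C[C@@H]4COC(=O)[C@@]4(OC(C)=O)Cc4ccc(OCc5ccccc5)c(OC)c4)cc(OC)c3OCc3ccccc3)c2)ccc1OCc1ccccc1
A4 | alternative 2 | bis(3-acetyl lactone): 14 with an acetyl group in place of each C3 hydroxyl, acetyl cis to the C4 arm | COc1cc(C[C@]2(C(C)=O)C(=O)OC[C@H]2Cc2cc(OC)c(OCc3ccccc3)c(-c3cc(C[C@@H]4COC(=O)[C@@]4(C(C)=O)Cc4ccc(OCc5ccccc5)c(OC)c4)cc(OC)c3OCc3ccccc3)c2)ccc1OCc1ccccc1
A5 | alternative 3 | tetramethyl bis[(2R,3S)-3-(arylmethyl)malate] on the O-benzylated biaryl | COC(=O)[C@H](O)[C@@H](C(=O)OC)Cc1cc(OC)c(OCc2ccccc2)c(c1)-c1cc(C[C@H](C(=O)OC)[C@@H](O)C(=O)OC)cc(OC)c1OCc1ccccc1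
A6 | alternative 3 | dimethyl (R)-malate | COC(=O)C[C@@H](O)C(=O)OC
A7 | alternative 3 | 2,2'-bis(benzyloxy)-5,5'-bis(bromomethyl)-3,3'-dimethoxybiphenyl | BrCc1cc(OC)c(OCc2ccccc2)c(c1)-c1cc(CBr)cc(OC)c1OCc1ccccc1
A8 | alternative 3 | (3R,4R,3'R,4'R)-bis(α-hydroxy lactone), the C3 epimer of 10 (hydroxyl cis to the C4 arm) | O[C@H]1C(=O)OC[C@H]1Cc1cc(OC)c(OCc2ccccc2)c(c1)-c1cc(C[C@@H]2COC(=O)[C@@H]2O)cc(OC)c1OCc1ccccc1
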